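**Plan**

- Retrosynthesis: the acyl carbon–pyridine C3 bond is cut first (decalin aldehyde plus C3-lithiated pyridine), then the pyridine C5–C1′ bond (5-lithiopyridine plus a 4-silyloxycyclohexenone). In the decalin the formyl carbon on C2, the C1–allyl bond and the C2–C3 bond of ring A are removed, and last the C4a–C8a bond of ring B.
- Enabling feature: ring B (C4a, C5, C6, C7 with its methyl, C8, C8a) together with C4 and its methyl is the carbon chain of citronellal. The aldehyde carbon is C8a, the stereocentre is C7 and the trisubstituted alkene is C4a=C4, so a malonate condensed onto C8a can be closed onto C4a by an ene reaction.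
- Forward, decalin: ring B by the ene reaction; ring A by acylation of the isopropenyl CH2 (future C3) with one malonate carbonyl (future C2). The second ester steers allylation to C1 and is then excised; C2=O is homologated to C2–CHO and the allyl group is moved to the (E)-propenyl position.
- Forward, heterocycle: pyridine C5 adds to the silyloxy enone, the cyclohexene is epoxidised, C3 is lithiated and joined to the decalin aldehyde; oxidation and fluoride deprotection finish.
- Stereochemistry: C7 of (S)-citronellal sets C4a and C8a (chair ene transition state). C1 is set by equilibration next to the C2 ketone, C2 by axial protonation (still correctable α to the final ketone). C4′ of the (R)-enone directs C1′ (anti addition) and the epoxide (anti to both silyloxy groups).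

Key step: step 2

Assumption: (4R)-4-[(tert-butyldimethylsilyl)oxy]cyclohex-2-en-1-one is taken as a purchasable single enantiomer.
Numbering: decalin carbons as in naphthalene (C1 propenyl, C2 acyl, C4 and C7 methyl); cyclohexyl carbons C1′–C6′ from the pyridyl-bearing carbon.

**Route**

Step 1
Reactants: 1 (S)-citronellal; 2 dimethyl malonate
Product: 3 dimethyl 2-[(3S)-3,7-dimethyloct-6-en-1-ylidene]propanedioate
Conditions: piperidine (cat.), AcOH (cat.), CH2Cl2, 0 °C → rt
Reagents that add atoms: none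
Why: Knoevenagel condensation of an aliphatic aldehyde with a malonate under piperidinium acetate catalysis should give the alkylidene malonate without touching the C3 stereocentre.

Step 2
Reactants: 3 dimethyl 2-[(3S)-3,7-dimethyloct-6-en-1-ylidene]propanedioate
Product: 4 dimethyl 2-[(1S,2S,5S)-5-methyl-2-(prop-1-en-2-yl)cyclohexyl]propanedioate (all three ring substituents equatorial)
Conditions: FeCl3 on Al2O3, CH2Cl2, −78 °C → rt
Reagents that add atoms: none
Why: The Lewis acid chelates the two ester carbonyls and makes the alkylidene carbon (future C8a) electrophilic; the prenyl alkene carbon (future C4a) bonds to it while a hydrogen of an allylic methyl group passes to the malonate carbon, a Lewis acid-promoted intramolecular ene reaction of the kind established for citronellal-derived alkylidene malonates. Ring B closes as a six-membered ring in an exo mode with respect to both π bonds, so that the malonate carbon (future C1) and the isopropenyl carbon (future C4) end up outside the ring. C8a and C4a are set together in a chair transition state in which the C7 methyl group sits equatorial and the two reacting termini are trans-diequatorial, which relays the single stereocentre of the terpene to both new centres. The step needs ene closure in preference to hetero-Diels–Alder addition and to the cis isomer; the diester is a poor heterodiene and the chair with an axial terminus is disfavoured.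

Step 3
Reactants: 4 dimethyl 2-[(1S,2S,5S)-5-methyl-2-(prop-1-en-2-yl)cyclohexyl]propanedioate
Product: 5 (2RS)-3-methoxy-2-[(1S,2S,5S)-5-methyl-2-(prop-1-en-2-yl)cyclohexyl]-3-oxopropanoic acid
Conditions: KOH (1 equiv), MeOH–H2O, 0 °C → rt; then aq. HCl
Reagents that add atoms: potassium hydroxide, [K+].[OH-]
Why: Half-saponification of a substituted malonate should stop at the mono-acid because the carboxylate resists a second attack; the configuration at the malonate carbon is of no consequence since C1 is equilibrated later.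

Step 4
Reactants: 5 (2RS)-3-methoxy-2-[(1S,2S,5S)-5-methyl-2-(prop-1-en-2-yl)cyclohexyl]-3-oxopropanoic acid
Product: 7 methyl (4aS,7S,8aS)-4,7-dimethyl-2-oxo-1,2,4a,5,6,7,8,8a-octahydronaphthalene-1-carboxylate (trans-fused; C1 labile), via acid chloride 6 (not isolated)
Conditions: (COCl)2, DMF (cat.), CH2Cl2, 0 °C → rt; evaporate; SnCl4, CH2Cl2, −78 → 0 °C; then Et3N
Reagents that add atoms: none
Why: Intramolecular Friedel–Crafts-type acylation of an alkene, as known for 5-methylhex-5-enoyl chlorides: the terminal CH2 of the isopropenyl group attacks the activated acyl chloride to form C2–C3 and a tertiary cation at C4, and loss of HCl (completed by the amine) should give the conjugated enone with ring A trans-fused because both arms are equatorial on ring B.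

Step 5
Reactants: 7 methyl (4aS,7S,8aS)-4,7-dimethyl-2-oxo-1,2,4a,5,6,7,8,8a-octahydronaphthalene-1-carboxylate
Product: 8 methyl (4aS,7S,8aS)-4,7-dimethyl-2-oxo-1-(prop-2-en-1-yl)-1,2,4a,5,6,7,8,8a-octahydronaphthalene-1-carboxylate (C1 epimers, both usable)
Conditions: K2CO3, allyl bromide, acetone, reflux
Reagents that add atoms: allyl bromide, C=CCBr
Why: C-alkylation of a cyclic β-keto ester enolate with an allylic halide is reliable and occurs only at the doubly activated C1.

Step 6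
Reactants: 8 methyl (4aS,7S,8aS)-4,7-dimethyl-2-oxo-1-(prop-2-en-1-yl)-1,2,4a,5,6,7,8,8a-octahydronaphthalene-1-carboxylate
Product: 9 (1R,4aS,7S,8aS)-4,7-dimethyl-1-(prop-2-en-1-yl)-4a,5,6,7,8,8a-hexahydronaphthalen-2(1H)-one (allyl equatorial)
Conditions: LiCl, H2O, DMSO, 150 °C
Reagents that add atoms: none
Why: Krapcho dealkoxycarbonylation removes the ester of an α,α-disubstituted β-keto ester, and C1, now enolisable next to the C2 ketone, should settle under these conditions in the more stable equatorial configuration, which is that of the target.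

Step 7
Reactants: 9 (1R,4aS,7S,8aS)-4,7-dimethyl-1-(prop-2-en-1-yl)-4a,5,6,7,8,8a-hexahydronaphthalen-2(1H)-one
Product: 10 (1R,4aS,7S,8aS)-2-(methoxymethylidene)-4,7-dimethyl-1-(prop-2-en-1-yl)-1,2,4a,5,6,7,8,8a-octahydronaphthalene (E/Z mixture at the enol ether)
Conditions: Ph3P(CH2OMe)Cl, KN(SiMe3)2, THF, 0 °C; then 9, 0 °C → rt
Reagents that add atoms: (methoxymethyl)triphenylphosphonium chloride, COC[P+](c1ccccc1)(c1ccccc1)c1ccccc1.[Cl-]
Why: Wittig olefination with the small, reactive methoxymethylene ylide is the standard one-carbon homologation of ketones and enones and leaves the ring alkene in place as part of a dienol ether.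

Step 8
Reactants: 10 (1R,4aS,7S,8aS)-2-(methoxymethylidene)-4,7-dimethyl-1-(prop-2-en-1-yl)-1,2,4a,5,6,7,8,8a-octahydronaphthalene
Product: 11 (1R,2S,4aS,7S,8aR)-4,7-dimethyl-1-(prop-2-en-1-yl)-1,2,4a,5,6,7,8,8a-octahydronaphthalene-2-carbaldehyde
Conditions: TsOH·H2O (cat.), acetone–H2O, 0 °C → rt
Reagents that add atoms: water, O
Why: Acid hydrolysis of a dienol ether proceeds by kinetic protonation at the α-carbon (C2), which should give the β,γ-unsaturated aldehyde with C3=C4 retained, axial protonation placing the formyl group equatorial and trans to the allyl group.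

Step 9
Reactants: 11 (1R,2S,4aS,7S,8aR)-4,7-dimethyl-1-(prop-2-en-1-yl)-1,2,4a,5,6,7,8,8a-octahydronaphthalene-2-carbaldehyde
Product: 12 (1R,2S,4aS,7S,8aR)-4,7-dimethyl-1-[(1E)-prop-1-en-1-yl]-1,2,4a,5,6,7,8,8a-octahydronaphthalene-2-carbaldehyde
Conditions: Pd(dba)2 (cat.), P(t-Bu)3 (cat.), i-PrCOCl (cat.), toluene, 80 °C
Reagents that add atoms: none
Why: A bulky palladium hydride formed in situ moves a terminal alkene by one position to the (E)-2-alkene by insertion and β-hydride elimination; a further shift would need a trisubstituted alkene at the branched C1, and the ring alkene is too hindered to insert.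

Step 10
Reactants: 13 5-bromo-2,4-dichloropyridine
Product: 14 5-bromo-2,4-bis[2-(trimethylsilyl)ethoxy]pyridine
Conditions: 2-(trimethylsilyl)ethanol (2.5 equiv), NaH, DMF, 0 → 80 °C
Reagents that add atoms: 2-(trimethylsilyl)ethanol, C[Si](C)(C)CCO
Why: Nucleophilic aromatic substitution by an alkoxide displaces the 4- and then the 2-chloride of the pyridine, while the 5-bromide, which is not activated by the ring nitrogen, stays.

Step 11
Reactants: 14 5-bromo-2,4-bis[2-(trimethylsilyl)ethoxy]pyridine; 15 (4R)-4-[(tert-butyldimethylsilyl)oxy]cyclohex-2-en-1-one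
Product: 17 (1S,4R)-1-{4,6-bis[2-(trimethylsilyl)ethoxy]pyridin-3-yl}-4-[(tert-butyldimethylsilyl)oxy]cyclohex-2-en-1-ol (hydroxyl cis to the silyloxy group), via 5-lithiopyridine 16 (not isolated)
Conditions: n-BuLi, THF, −78 °C; then 15, −78 °C; aq. NH4Cl
Reagents that add atoms: none
Why: Bromine–lithium exchange followed by 1,2-addition of the aryllithium to the enone, which should occur by axial attack on the half-chair from the face opposite the pseudo-axial C4′ silyloxy group, so that the new tertiary hydroxyl at C1′ is cis to it.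

Step 12
Reactants: 17 (1S,4R)-1-{4,6-bis[2-(trimethylsilyl)ethoxy]pyridin-3-yl}-4-[(tert-butyldimethylsilyl)oxy]cyclohex-2-en-1-ol
Product: 18 5-[(1S,4R)-4-[(tert-butyldimethylsilyl)oxy]-1-[(triethylsilyl)oxy]cyclohex-2-en-1-yl]-2,4-bis[2-(trimethylsilyl)ethoxy]pyridine
Conditions: Et3SiOTf, 2,6-lutidine, CH2Cl2, −78 → 0 °C
Reagents that add atoms: triethylsilyl trifluoromethanesulfonate, CC[Si](CC)(CC)OS(=O)(=O)C(F)(F)F
Why: A silyl triflate with a hindered pyridine base silylates tertiary alcohols, and capping the hydroxyl removes any syn-directing effect in the epoxidation that follows.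

Step 13
Reactants: 18 5-[(1S,4R)-4-[(tert-butyldimethylsilyl)oxy]-1-[(triethylsilyl)oxy]cyclohex-2-en-1-yl]-2,4-bis[2-(trimethylsilyl)ethoxy]pyridine
Product: 19 5-[(1R,2S,3R,4R)-4-[(tert-butyldimethylsilyl)oxy]-2,3-epoxy-1-[(triethylsilyl)oxy]cyclohexyl]-2,4-bis[2-(trimethylsilyl)ethoxy]pyridine (epoxide oxygen trans to both silyloxy groups, cis to the pyridyl group)
Conditions: mCPBA, NaHCO3, CH2Cl2, 0 °C → rt
Reagents that add atoms: 3-chloroperoxybenzoic acid, OOC(=O)c1cccc(Cl)c1
Why: Prilezhaev epoxidation of a cyclic cis-alkene should take place on the face opposite both allylic silyloxy groups (the C1′ silyloxy group is pseudo-axial when the aryl group is pseudo-equatorial), setting C2′ and C3′, while the pyridine nitrogen flanked by a 2-alkoxy group is a poor nucleophile toward the peracid.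

Step 14
Reactants: 19 5-[(1R,2S,3R,4R)-4-[(tert-butyldimethylsilyl)oxy]-2,3-epoxy-1-[(triethylsilyl)oxy]cyclohexyl]-2,4-bis[2-(trimethylsilyl)ethoxy]pyridine; 12 (1R,2S,4aS,7S,8aR)-4,7-dimethyl-1-[(1E)-prop-1-en-1-yl]-1,2,4a,5,6,7,8,8a-octahydronaphthalene-2-carbaldehyde
Product: 21 (RS)-{(1R,2S,4aS,7S,8aR)-4,7-dimethyl-1-[(1E)-prop-1-en-1-yl]-1,2,4a,5,6,7,8,8a-octahydronaphthalen-2-yl}{5-[(1R,2S,3R,4R)-4-[(tert-butyldimethylsilyl)oxy]-2,3-epoxy-1-[(triethylsilyl)oxy]cyclohexyl]-2,4-bis[2-(trimethylsilyl)ethoxy]pyridin-3-yl}methanol (carbinol epimers), via 3-lithiopyridine 20 (not isolated)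
Conditions: t-BuLi, THF, −78 °C; then 12, −78 °C; aq. NH4Cl
Reagents that add atoms: none
Why: Directed ortho-metalation at C3, the position between the two alkoxy groups, followed by addition of the aryllithium to the aldehyde is the established way to 3-acyl-2,4-dialkoxypyridines, and at −78 °C the epoxide and silyl ethers should not react with the base.

Step 15
Reactants: 21 the carbinol of step 14
Product: 22 {(1R,2S,4aS,7S,8aR)-4,7-dimethyl-1-[(1E)-prop-1-en-1-yl]-1,2,4a,5,6,7,8,8a-octahydronaphthalen-2-yl}{5-[(1R,2S,3R,4R)-4-[(tert-butyldimethylsilyl)oxy]-2,3-epoxy-1-[(triethylsilyl)oxy]cyclohexyl]-2,4-bis[2-(trimethylsilyl)ethoxy]pyridin-3-yl}methanone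
Conditions: Dess–Martin periodinane, NaHCO3, CH2Cl2, 0 °C → rt
Reagents that add atoms: none
Why: Dess–Martin oxidation converts the hindered secondary carbinol into the ketone under buffered, near-neutral conditions that spare the epoxide, the silyl ethers and the β,γ-alkene, and removes the carbinol stereocentre; a minor C2 epimer, if carried through, can equilibrate α to this ketone to the trans-diequatorial arrangement.

Step 16
Reactants: 22 the ketone of step 15
Product: 23 3-{[(1R,2S,4aS,7S,8aR)-4,7-dimethyl-1-[(1E)-prop-1-en-1-yl]-1,2,4a,5,6,7,8,8a-octahydronaphthalen-2-yl]carbonyl}-5-[(1R,2S,3S,4R)-2,3-epoxy-1,4-dihydroxycyclohexyl]-4-hydroxypyridin-2(1H)-one (CNP0494338.1)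
Conditions: Bu4NF, AcOH, THF, 0 °C → rt
Reagents that add atoms: none
Why: Fluoride cleaves both silyl ethers and triggers β-elimination of the two 2-(trimethylsilyl)ethyl ethers (ethene and fluorotrimethylsilane leave), freeing the 4-hydroxy-2-pyridone, and the acetic acid buffer should keep the free epoxy alcohols from base-induced epoxide migration.

**Compound list**

1 | (S)-citronellal, (3S)-3,7-dimethyloct-6-enal | C[C@@H](CCC=C(C)C)CC=O | starting material
2 | dimethyl malonate | COC(=O)CC(=O)OC | starting material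
3 | dimethyl 2-[(3S)-3,7-dimethyloct-6-en-1-ylidene]propanedioate | COC(=O)C(=CC[C@@H](C)CCC=C(C)C)C(=O)OC | intermediate
4 | dimethyl 2-[(1S,2S,5S)-5-methyl-2-(prop-1-en-2-yl)cyclohexyl]propanedioate | COC(=O)C(C(=O)OC)[C@H]1C[C@@H](C)CC[C@@H]1C(C)=C | intermediate
5 | (2RS)-3-methoxy-2-[(1S,2S,5S)-5-methyl-2-(prop-1-en-2-yl)cyclohexyl]-3-oxopropanoic acid | COC(=O)C(C(O)=O)[C@H]1C[C@@H](C)CC[C@@H]1C(C)=C | intermediate
6 | methyl (2RS)-3-chloro-2-[(1S,2S,5S)-5-methyl-2-(prop-1-en-2-yl)cyclohexyl]-3-oxopropanoate | COC(=O)C(C(Cl)=O)[C@H]1C[C@@H](C)CC[C@@H]1C(C)=C | intermediate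
7 | methyl (4aS,7S,8aS)-4,7-dimethyl-2-oxo-1,2,4a,5,6,7,8,8a-octahydronaphthalene-1-carboxylate (C1 labile) | COC(=O)C1[C@H]2C[C@@H](C)CC[C@@H]2C(C)=CC1=O | intermediate
8 | methyl (4aS,7S,8aS)-4,7-dimethyl-2-oxo-1-(prop-2-en-1-yl)-1,2,4a,5,6,7,8,8a-octahydronaphthalene-1-carboxylate (C1 epimers) | C=CCC1(C(=O)OC)[C@H]2C[C@@H](C)CC[C@@H]2C(C)=CC1=O | intermediate
9 | (1R,4aS,7S,8aS)-4,7-dimethyl-1-(prop-2-en-1-yl)-4a,5,6,7,8,8a-hexahydronaphthalen-2(1H)-one | C=CC[C@@H]1[C@H]2C[C@@H](C)CC[C@@H]2C(C)=CC1=O | intermediate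
10 | (1R,4aS,7S,8aS)-2-(methoxymethylidene)-4,7-dimethyl-1-(prop-2-en-1-yl)-1,2,4a,5,6,7,8,8a-octahydronaphthalene (E/Z) | C=CC[C@@H]1[C@H]2C[C@@H](C)CC[C@@H]2C(C)=CC1=COC | intermediate
11 | (1R,2S,4aS,7S,8aR)-4,7-dimethyl-1-(prop-2-en-1-yl)-1,2,4a,5,6,7,8,8a-octahydronaphthalene-2-carbaldehyde | C=CC[C@@H]1[C@H]2C[C@@H](C)CC[C@@H]2C(C)=C[C@H]1C=O | intermediate
12 | (1R,2S,4aS,7S,8aR)-4,7-dimethyl-1-[(1E)-prop-1-en-1-yl]-1,2,4a,5,6,7,8,8a-octahydronaphthalene-2-carbaldehyde | C/C=C/[C@@H]1[C@H]2C[C@@H](C)CC[C@@H]2C(C)=C[C@H]1C=O | intermediate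
13 | 5-bromo-2,4-dichloropyridine | Clc1cc(Cl)c(Br)cn1 | starting material
14 | 5-bromo-2,4-bis[2-(trimethylsilyl)ethoxy]pyridine | C[Si](C)(C)CCOc1cc(OCC[Si](C)(C)C)c(Br)cn1 | intermediate
15 | (4R)-4-[(tert-butyldimethylsilyl)oxy]cyclohex-2-en-1-one | O=C1C=C[C@H](O[Si](C)(C)C(C)(C)C)CC1 | starting material
16 | {4,6-bis[2-(trimethylsilyl)ethoxy]pyridin-3-yl}lithium | [Li]c1cnc(OCC[Si](C)(C)C)cc1OCC[Si](C)(C)C | intermediate
17 | (1S,4R)-1-{4,6-bis[2-(trimethylsilyl)ethoxy]pyridin-3-yl}-4-[(tert-butyldimethylsilyl)oxy]cyclohex-2-en-1-ol | C[Si](C)(C)CCOc1cc(OCC[Si](C)(C)C)c(cn1)[C@]1(O)CC[C@@H](O[Si](C)(C)C(C)(C)C)C=C1 | intermediate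
18 | 5-[(1S,4R)-4-[(tert-butyldimethylsilyl)oxy]-1-[(triethylsilyl)oxy]cyclohex-2-en-1-yl]-2,4-bis[2-(trimethylsilyl)ethoxy]pyridine | C[Si](C)(C)CCOc1cc(OCC[Si](C)(C)C)c(cn1)[C@]1(O[Si](CC)(CC)CC)CC[C@@H](O[Si](C)(C)C(C)(C)C)C=C1 | intermediate
19 | 5-[(1R,2S,3R,4R)-4-[(tert-butyldimethylsilyl)oxy]-2,3-epoxy-1-[(triethylsilyl)oxy]cyclohexyl]-2,4-bis[2-(trimethylsilyl)ethoxy]pyridine | C[Si](C)(C)CCOc1cc(OCC[Si](C)(C)C)c(cn1)[C@]1(O[Si](CC)(CC)CC)CC[C@@H](O[Si](C)(C)C(C)(C)C)[C@@H]2O[C@@H]21 | intermediate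
20 | {5-[(1R,2S,3R,4R)-4-[(tert-butyldimethylsilyl)oxy]-2,3-epoxy-1-[(triethylsilyl)oxy]cyclohexyl]-2,4-bis[2-(trimethylsilyl)ethoxy]pyridin-3-yl}lithium | C[Si](C)(C)CCOc1ncc(c(OCC[Si](C)(C)C)c1[Li])[C@]1(O[Si](CC)(CC)CC)CC[C@@H](O[Si](C)(C)C(C)(C)C)[C@@H]2O[C@@H]21 | intermediate
21 | (RS)-{(1R,2S,4aS,7S,8aR)-4,7-dimethyl-1-[(1E)-prop-1-en-1-yl]-1,2,4a,5,6,7,8,8a-octahydronaphthalen-2-yl}{5-[(1R,2S,3R,4R)-4-[(tert-butyldimethylsilyl)oxy]-2,3-epoxy-1-[(triethylsilyl)oxy]cyclohexyl]-2,4-bis[2-(trimethylsilyl)ethoxy]pyridin-3-yl}methanol | C/C=C/[C@@H]1[C@H]2C[C@@H](C)CC[C@@H]2C(C)=C[C@H]1C(O)c1c(OCC[Si](C)(C)C)c(cnc1OCC[Si](C)(C)C)[C@]1(O[Si](CC)(CC)CC)CC[C@@H](O[Si](C)(C)C(C)(C)C)[C@@H]2O[C@@H]21 | intermediate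
22 | {(1R,2S,4aS,7S,8aR)-4,7-dimethyl-1-[(1E)-prop-1-en-1-yl]-1,2,4a,5,6,7,8,8a-octahydronaphthalen-2-yl}{5-[(1R,2S,3R,4R)-4-[(tert-butyldimethylsilyl)oxy]-2,3-epoxy-1-[(triethylsilyl)oxy]cyclohexyl]-2,4-bis[2-(trimethylsilyl)ethoxy]pyridin-3-yl}methanone | C/C=C/[C@@H]1[C@H]2C[C@@H](C)CC[C@@H]2C(C)=C[C@H]1C(=O)c1c(OCC[Si](C)(C)C)c(cnc1OCC[Si](C)(C)C)[C@]1(O[Si](CC)(CC)CC)CC[C@@H](O[Si](C)(C)C(C)(C)C)[C@@H]2O[C@@H]21 | intermediate
23 | 3-{[(1R,2S,4aS,7S,8aR)-4,7-dimethyl-1-[(1E)-prop-1-en-1-yl]-1,2,4a,5,6,7,8,8a-octahydronaphthalen-2-yl]carbonyl}-5-[(1R,2S,3S,4R)-2,3-epoxy-1,4-dihydroxycyclohexyl]-4-hydroxypyridin-2(1H)-one | C/C=C/[C@@H]1[C@H]2C[C@@H](C)CC[C@@H]2C(C)=C[C@H]1C(=O)c1c(O)c([C@]2(O)CC[C@@H](O)[C@@H]3O[C@@H]32)c[nH]c1=O | target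

**Step count and risks**

Total steps: 16. Longest linear sequence: 12 (steps 1–9, then 14–16); the pyridine branch (steps 10–13) joins at step 14.

Steps most likely to fail:

1. Step 4. Hydrochlorination or lactonisation at the isopropenyl group, or acid-induced alkene migration, may outrun C-acylation. Fallback (ring A by metathesis instead of acylation), setting out from 4: Krapcho dealkoxycarbonylation (LiCl, wet DMSO, 150 °C) would give methyl 2-[(1R,2S,5S)-5-methyl-2-(prop-1-en-2-yl)cyclohexyl]acetate F1. MeNH(OMe)·HCl with i-PrMgCl converts it into the Weinreb amide N-methoxy-N-methyl-2-[(1R,2S,5S)-5-methyl-2-(prop-1-en-2-yl)cyclohexyl]acetamide F2. Vinylmagnesium bromide then gives the vinyl ketone 1-[(1R,2S,5S)-5-methyl-2-(prop-1-en-2-yl)cyclohexyl]but-3-en-2-one F3. Ring-closing metathesis with the second-generation Grubbs catalyst closes C3=C4 to the enone (4aS,7S,8aR)-4,7-dimethyl-4a,5,6,7,8,8a-hexahydronaphthalen-2(1H)-one F4. Kinetic deprotonation at C1 (LiN(i-Pr)2, THF, −78 °C), allyl bromide and base equilibration return to the route at 9.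

2. Step 13. The peracid may attack the wrong alkene face or the pyridine nitrogen. Fallback (dihydroxylation followed by stereospecific closure), setting out from 18: OsO4 (cat.) with N-methylmorpholine N-oxide does not oxidise the pyridine nitrogen and should add anti to both allylic silyloxy groups, giving (1R,2S,3R,4R)-1-{4,6-bis[2-(trimethylsilyl)ethoxy]pyridin-3-yl}-4-[(tert-butyldimethylsilyl)oxy]-1-[(triethylsilyl)oxy]cyclohexane-2,3-diol F5. Trimethyl orthoacetate/PPTS and then acetyl bromide open the derived acetoxonium ion with inversion at C3′ to (1R,2R,3S,4R)-3-bromo-1-{4,6-bis[2-(trimethylsilyl)ethoxy]pyridin-3-yl}-4-[(tert-butyldimethylsilyl)oxy]-1-[(triethylsilyl)oxy]cyclohexan-2-yl acetate F6. K2CO3 in MeOH cleaves the acetate and the C2′ alkoxide displaces bromide, closing the epoxide on the face of the original diol and returning to the route at 19.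

3. Step 14. The alkyllithium may attack the epoxide or the pyridine ring in competition with deprotonation at C3. Fallback (halogen–lithium exchange instead of deprotonation), setting out from 18, which carries no epoxide: t-BuLi and then 1,2-dibromotetrachloroethane give 3-bromo-5-[(1S,4R)-4-[(tert-butyldimethylsilyl)oxy]-1-[(triethylsilyl)oxy]cyclohex-2-en-1-yl]-2,4-bis[2-(trimethylsilyl)ethoxy]pyridine F7. Epoxidation as in step 13 gives 3-bromo-5-[(1R,2S,3R,4R)-4-[(tert-butyldimethylsilyl)oxy]-2,3-epoxy-1-[(triethylsilyl)oxy]cyclohexyl]-2,4-bis[2-(trimethylsilyl)ethoxy]pyridine F8. n-BuLi at −78 °C exchanges bromine for lithium far faster than it can attack the epoxide and regenerates 20, where the route is rejoined and continued with 12 to 21.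

Further compounds
F1 | step 4 | methyl 2-[(1R,2S,5S)-5-methyl-2-(prop-1-en-2-yl)cyclohexyl]acetate | COC(=O)C[C@H]1C[C@@H](C)CC[C@@H]1C(C)=C
F2 | step 4 | N-methoxy-N-methyl-2-[(1R,2S,5S)-5-methyl-2-(prop-1-en-2-yl)cyclohexyl]acetamide | CON(C)C(=O)C[C@H]1C[C@@H](C)CC[C@@H]1C(C)=C
F3 | step 4 | 1-[(1R,2S,5S)-5-methyl-2-(prop-1-en-2-yl)cyclohexyl]but-3-en-2-one | C=CC(=O)C[C@H]1C[C@@H](C)CC[C@@H]1C(C)=C
F4 | step 4 | (4aS,7S,8aR)-4,7-dimethyl-4a,5,6,7,8,8a-hexahydronaphthalen-2(1H)-one | O=C1C[C@H]2C[C@@H](C)CC[C@@H]2C(C)=C1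
F5 | step 13 | (1R,2S,3R,4R)-1-{4,6-bis[2-(trimethylsilyl)ethoxy]pyridin-3-yl}-4-[(tert-butyldimethylsilyl)oxy]-1-[(triethylsilyl)oxy]cyclohexane-2,3-diol | C[Si](C)(C)CCOc1cc(OCC[Si](C)(C)C)c(cn1)[C@]1(O[Si](CC)(CC)CC)CC[C@@H](O[Si](C)(C)C(C)(C)C)[C@H](O)[C@@H]1O
F6 | step 13 | (1R,2R,3S,4R)-3-bromo-1-{4,6-bis[2-(trimethylsilyl)ethoxy]pyridin-3-yl}-4-[(tert-butyldimethylsilyl)oxy]-1-[(triethylsilyl)oxy]cyclohexan-2-yl acetate | C[Si](C)(C)CCOc1cc(OCC[Si](C)(C)C)c(cn1)[C@]1(O[Si](CC)(CC)CC)CC[C@@H](O[Si](C)(C)C(C)(C)C)[C@@H](Br)[C@@H]1OC(C)=O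
F7 | step 14 | 3-bromo-5-[(1S,4R)-4-[(tert-butyldimethylsilyl)oxy]-1-[(triethylsilyl)oxy]cyclohex-2-en-1-yl]-2,4-bis[2-(trimethylsilyl)ethoxy]pyridine | C[Si](C)(C)CCOc1ncc(c(OCC[Si](C)(C)C)c1Br)[C@]1(O[Si](CC)(CC)CC)CC[C@@H](O[Si](C)(C)C(C)(C)C)C=C1
F8 | step 14 | 3-bromo-5-[(1R,2S,3R,4R)-4-[(tert-butyldimethylsilyl)oxy]-2,3-epoxy-1-[(triethylsilyl)oxy]cyclohexyl]-2,4-bis[2-(trimethylsilyl)ethoxy]pyridine | C[Si](C)(C)CCOc1ncc(c(OCC[Si](C)(C)C)c1Br)[C@]1(O[Si](CC)(CC)CC)CC[C@@H](O[Si](C)(C)C(C)(C)C)[C@@H]2O[C@@H]21
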